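**Retrosynthetic overview**
1. Target 21 ⇒ 8‑hydroxy macrocycle 19 + (R)‑2‑methylbutanoic acid 20 (last‑step esterification at O‑8).
2. 19 ⇒ 2‑oxoaldehyde 18 by the C7–C8 bond: a visible‑light, chromium‑catalysed intramolecular allylation of the aldehyde by its own 3‑(bromomethyl)butenolide closes the ten‑membered carbocycle, unveils the α‑methylene lactone and sets C‑7 and C‑8 from C‑6.
3. 18 ⇒ 15 ⇒ triol 11: butenolide by ring‑closing metathesis of a C‑6 2‑(bromomethyl)acrylate; C‑8/C‑9 dicarbonyl from a terminal vinyl group; O‑6 then O‑5 acylated.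
4. 11 ⇒ bromide 3 + ester 6: C3–C4 bond by Grignard/Weinreb ketone synthesis, C‑4 set by chelation‑controlled MeMgBr addition; 3 from (R)‑β‑citronellene 1 (C‑10), 6 from L‑tartrate acetonide 4 (C‑5, C‑6).
5. Ring order: butenolide first (step 8), ten‑membered ring second (step 11).

Assumption: positions are given in germacrane numbering (ring C‑1 to C‑10, lactone C‑6/C‑7/C‑11/C‑12, methylidene C‑13, methyls C‑14 on C‑10 and C‑15 on C‑4); 1, 4, 12 and 20 are taken as catalogue compounds.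

**Route**

Step 1
Reactants: 1 (R)‑β‑citronellene [(3R)‑3,7‑dimethylocta‑1,6‑diene]
Product: 2 (4R)‑4‑methylhex‑5‑en‑1‑ol
Conditions: O3 (1.0 equiv, Sudan red 7B end‑point), CH2Cl2/MeOH 4:1, −78 °C; then NaBH4, −78 °C → rt
Reagents that add atoms: ozone, [O-][O+]=O
Why: Chemoselective ozonolysis with reductive work‑up: the electron‑rich trisubstituted alkene reacts far faster than the monosubstituted vinyl group, and the bought stereocentre (future C‑10) is not touched.

Step 2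
Reactants: 2 (4R)‑4‑methylhex‑5‑en‑1‑ol
Product: 3 (3R)‑6‑bromo‑3‑methylhex‑1‑ene
Conditions: CBr4, PPh3, CH2Cl2, 0 °C
Reagents that add atoms: carbon tetrabromide, BrC(Br)(Br)Br
Why: Appel bromination of a primary alcohol, remote from the stereocentre.

Step 3
Reactants: 4 dimethyl (4R,5R)‑2,2‑dimethyl‑1,3‑dioxolane‑4,5‑dicarboxylate (dimethyl 2,3‑O‑isopropylidene‑L‑tartrate)
Product: 6 methyl (4R,5S)‑5‑ethenyl‑2,2‑dimethyl‑1,3‑dioxolane‑4‑carboxylate, via aldehyde ester 5 (not isolated)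
Conditions: iBu2AlH (1.05 equiv), toluene, −78 °C; then Ph3P=CH2 (from Ph3PCH3Br and KN(SiMe3)2, THF), −78 °C → rt
Reagents that add atoms: methyltriphenylphosphonium bromide, C[P+](c1ccccc1)(c1ccccc1)c1ccccc1.[Br-]
Why: Mono‑reduction of the C2‑symmetric diester (either ester gives the same product) to the aldehyde level and in situ Wittig methylenation; the two tartrate stereocentres (future C‑5 and C‑6) are kept, trans being also the stable dioxolane arrangement.

Step 4
Reactants: 3 (3R)‑6‑bromo‑3‑methylhex‑1‑ene, 6 methyl (4R,5S)‑5‑ethenyl‑2,2‑dimethyl‑1,3‑dioxolane‑4‑carboxylate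
Product: 9 (5R)‑1‑[(4R,5S)‑5‑ethenyl‑2,2‑dimethyl‑1,3‑dioxolan‑4‑yl]‑5‑methylhept‑6‑en‑1‑one, via Grignard reagent 7 (not isolated), via Weinreb amide 8 (not isolated)
Conditions: 3, Mg, THF, 0 °C → rt (gives 7); separately 6, MeNH(OMe)·HCl, iPrMgCl, THF, −20 °C (gives 8); then 7, −20 → 0 °C; aq NH4Cl
Reagents that add atoms: none
Why: Weinreb ketone synthesis in one pot: ester‑to‑amide exchange by the magnesium amide, then Grignard addition that stops at the ketone through the chelated tetrahedral intermediate; forms the C3–C4 bond without creating a stereocentre.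

Step 5
Reactants: 9 (5R)‑1‑[(4R,5S)‑5‑ethenyl‑2,2‑dimethyl‑1,3‑dioxolan‑4‑yl]‑5‑methylhept‑6‑en‑1‑one
Product: 11 (3S,4R,5S,9R)‑5,9‑dimethylundeca‑1,10‑diene‑3,4,5‑triol, via acetonide alcohol 10 (not isolated)
Conditions: MgBr2·OEt2, CH2Cl2/Et2O, −78 °C, then MeMgBr; then 2 M aq HCl, MeOH, 40 °C
Reagents that add atoms: methylmagnesium bromide, C[Mg]Br
Why: Cram‑chelate‑controlled Grignard addition: magnesium bridges the ketone oxygen and the adjacent dioxolane oxygen on C‑5, so methyl enters from the face of the C‑5 hydrogen (anti to the C‑6 branch) and gives the (4S) tertiary alcohol; acid then hydrolyses the acetonide in the same pot.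

Step 6
Reactants: 11 (3S,4R,5S,9R)‑5,9‑dimethylundeca‑1,10‑diene‑3,4,5‑triol, 12 2‑(bromomethyl)prop‑2‑enoic acid
Product: 14 (3S,4R,5S,9R)‑4,5‑dihydroxy‑5,9‑dimethylundeca‑1,10‑dien‑3‑yl 2‑(bromomethyl)prop‑2‑enoate, via acid chloride 13 (not isolated)
Conditions: 12, (COCl)2, cat. DMF, CH2Cl2, 0 °C → rt, evaporate (gives 13); then 11, 2,4,6‑collidine, CH2Cl2, −78 → −40 °C
Reagents that add atoms: none
Why: Kinetic acylation with an acid chloride at the less hindered allylic O‑6 hydroxyl (the O‑5 hydroxyl sits next to the quaternary C‑4, and the tertiary hydroxyl is inert); hindered collidine does not attack the SN2'‑prone allylic bromide.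

Step 7
Reactants: 14 (3S,4R,5S,9R)‑4,5‑dihydroxy‑5,9‑dimethylundeca‑1,10‑dien‑3‑yl 2‑(bromomethyl)prop‑2‑enoate
Product: 15 (3S,4R,5S,9R)‑3‑{[2‑(bromomethyl)prop‑2‑enoyl]oxy}‑5‑hydroxy‑5,9‑dimethylundeca‑1,10‑dien‑4‑yl 2‑methylpropanoate
Conditions: iPrCOCl, 2,4,6‑collidine, CH2Cl2, 0 °C → rt
Reagents that add atoms: 2‑methylpropanoyl chloride, CC(C)C(Cl)=O
Why: Esterification of the only remaining secondary hydroxyl (O‑5) with an acid chloride and a non‑nucleophilic base; the tertiary C‑4 hydroxyl is too hindered to react and acyl migration towards the more hindered oxygen is uphill.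

Step 8
Reactants: 15 (3S,4R,5S,9R)‑3‑{[2‑(bromomethyl)prop‑2‑enoyl]oxy}‑5‑hydroxy‑5,9‑dimethylundeca‑1,10‑dien‑4‑yl 2‑methylpropanoate
Product: 16 (1R,2S,6R)‑1‑[(2S)‑4‑(bromomethyl)‑5‑oxo‑2,5‑dihydrofuran‑2‑yl]‑2‑hydroxy‑2,6‑dimethyloct‑7‑en‑1‑yl 2‑methylpropanoate
Conditions: second‑generation Hoveyda–Grubbs catalyst [RuCl2(H2IMes)(=CH‑C6H4‑2‑OiPr)] (5 mol%), toluene (3 mM), 80 °C
Reagents that add atoms: none
Why: Ring‑closing metathesis: five‑membered ring closure between the C‑7 vinyl group and the acrylate is fast, while the remote α‑branched vinyl group is a poor cross‑metathesis partner at this dilution; C‑6 is unchanged.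

Step 9
Reactants: 16 (1R,2S,6R)‑1‑[(2S)‑4‑(bromomethyl)‑5‑oxo‑2,5‑dihydrofuran‑2‑yl]‑2‑hydroxy‑2,6‑dimethyloct‑7‑en‑1‑yl 2‑methylpropanoate
Product: 17 (1R,2S,6R)‑1‑[(2S)‑4‑(bromomethyl)‑5‑oxo‑2,5‑dihydrofuran‑2‑yl]‑2,7,8‑trihydroxy‑2,6‑dimethyloctyl 2‑methylpropanoate (both epimers at the new secondary carbinol, germacrane C‑9)
Conditions: OsO4 (2 mol%), N‑methylmorpholine N‑oxide, citric acid, tBuOH/H2O 1:1, rt
Reagents that add atoms: N‑methylmorpholine N‑oxide, C[N+]1([O-])CCOCC1; water, O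
Why: Upjohn dihydroxylation goes to the isolated monosubstituted alkene, the electron‑poor trisubstituted butenolide alkene being much slower; citric acid keeps the amine by‑product protonated so it cannot displace the allylic bromide, and the new carbinol centre is erased in step 10.

Step 10
Reactants: 17 (1R,2S,6R)‑1‑[(2S)‑4‑(bromomethyl)‑5‑oxo‑2,5‑dihydrofuran‑2‑yl]‑2,7,8‑trihydroxy‑2,6‑dimethyloctyl 2‑methylpropanoate
Product: 18 (1R,2S,6R)‑1‑[(2S)‑4‑(bromomethyl)‑5‑oxo‑2,5‑dihydrofuran‑2‑yl]‑2‑hydroxy‑2,6‑dimethyl‑7,8‑dioxooctyl 2‑methylpropanoate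
Conditions: (COCl)2, DMSO, CH2Cl2, −78 °C; iPr2NEt, −78 → −30 °C; used crude after toluene azeotrope
Reagents that add atoms: none
Why: Double Swern oxidation turns the 1,2‑diol into the 2‑oxoaldehyde without C–C cleavage; the tertiary hydroxyl is inert and the cold, hindered‑base conditions spare the allylic bromide and the C‑10 stereocentre.

Step 11
Reactants: 18 (1R,2S,6R)‑1‑[(2S)‑4‑(bromomethyl)‑5‑oxo‑2,5‑dihydrofuran‑2‑yl]‑2‑hydroxy‑2,6‑dimethyl‑7,8‑dioxooctyl 2‑methylpropanoate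
Product: 19 (3aR,4R,6R,10S,11R,11aS)‑4,10‑dihydroxy‑6,10‑dimethyl‑3‑methylidene‑2,5‑dioxododecahydrocyclodeca[b]furan‑11‑yl 2‑methylpropanoate
Conditions: 2,4,5,6‑tetrakis(carbazol‑9‑yl)isophthalonitrile (4CzIPN, 3 mol%), CrCl3·3THF (20 mol%), diethyl 2,6‑dimethyl‑1,4‑dihydropyridine‑3,5‑dicarboxylate (Hantzsch ester, 2 equiv), degassed THF/DMF 4:1, 450 nm LEDs, 25 °C, 18 added by syringe pump over 12 h (2 mM final)
Reagents that add atoms: none
Why: Proposed new method: a light‑driven, chromium‑catalysed intramolecular Barbier (Nozaki–Hiyama–Kishi‑type) allylation with a 3‑(bromomethyl)butenolide as allyl donor and a 2‑oxoaldehyde as acceptor, closing a ten‑membered ring — excited 4CzIPN is quenched by the Hantzsch ester and its radical anion reduces trivalent to divalent chromium, which takes bromide from 18 to give an allyl radical that a second divalent chromium captures as a σ‑allyl trivalent chromium species bound at C‑13; this adds through its γ‑carbon C‑7 to the aldehyde C‑8 (far more electrophilic than the C‑9 ketone) in a closed six‑membered chair transition state, on the butenolide face anti to the C‑5 branch (sets C‑7, trans ring fusion) and with C‑6 and C‑9 both equatorial (sets C‑8 as in the target, both controlled by C‑6), the C11=C13 methylidene appearing as the bond forms, and the pyridinium formed from the Hantzsch ester protonates the chromium alkoxide to turn the catalyst over; slow addition keeps 18 below the catalyst concentration to suppress direct ketyl formation and dimerisation; closest known reaction type: dual photoredox/chromium‑catalysed allylation of aldehydes between two molecules, together with thermal chromium‑mediated additions of 3‑(bromomethyl)furan‑2(5H)‑ones to aldehydes and CrCl2‑mediated ten‑membered ring‑closing allylations.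

Step 12
Reactants: 19 (3aR,4R,6R,10S,11R,11aS)‑4,10‑dihydroxy‑6,10‑dimethyl‑3‑methylidene‑2,5‑dioxododecahydrocyclodeca[b]furan‑11‑yl 2‑methylpropanoate, 20 (2R)‑2‑methylbutanoic acid
Product: 21 (3aS,4R,6R,10S,11R,11aS)‑10‑hydroxy‑6,10‑dimethyl‑3‑methylidene‑4‑{[(2R)‑2‑methylbutanoyl]oxy}‑2,5‑dioxododecahydrocyclodeca[b]furan‑11‑yl 2‑methylpropanoate (CNP0071420.1)
Conditions: iPrN=C=NiPr, DMAP (10 mol%), CH2Cl2, 0 °C
Reagents that add atoms: none
Why: Steglich esterification of the secondary C‑8 hydroxyl (the tertiary C‑4 hydroxyl does not react); the acid stereocentre is bought and is not epimerised at 0 °C, and the change of the C‑7 descriptor from R to S is only a change in substituent priorities.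

**Compound list**
1 | (R)‑β‑citronellene, (3R)‑3,7‑dimethylocta‑1,6‑diene | C=C[C@H](C)CCC=C(C)C | starting material
2 | (4R)‑4‑methylhex‑5‑en‑1‑ol | C=C[C@H](C)CCCO | intermediate
3 | (3R)‑6‑bromo‑3‑methylhex‑1‑ene | C=C[C@H](C)CCCBr | intermediate
4 | dimethyl (4R,5R)‑2,2‑dimethyl‑1,3‑dioxolane‑4,5‑dicarboxylate | COC(=O)[C@@H]1OC(C)(C)O[C@H]1C(=O)OC | starting material
5 | methyl (4R,5R)‑5‑formyl‑2,2‑dimethyl‑1,3‑dioxolane‑4‑carboxylate | COC(=O)[C@@H]1OC(C)(C)O[C@H]1C=O | intermediate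
6 | methyl (4R,5S)‑5‑ethenyl‑2,2‑dimethyl‑1,3‑dioxolane‑4‑carboxylate | COC(=O)[C@@H]1OC(C)(C)O[C@H]1C=C | intermediate
7 | [(4R)‑4‑methylhex‑5‑en‑1‑yl]magnesium bromide | C=C[C@H](C)CCC[Mg]Br | intermediate
8 | (4R,5S)‑5‑ethenyl‑N‑methoxy‑N,2,2‑trimethyl‑1,3‑dioxolane‑4‑carboxamide | CON(C)C(=O)[C@@H]1OC(C)(C)O[C@H]1C=C | intermediate
9 | (5R)‑1‑[(4R,5S)‑5‑ethenyl‑2,2‑dimethyl‑1,3‑dioxolan‑4‑yl]‑5‑methylhept‑6‑en‑1‑one | C=C[C@H](C)CCCC(=O)[C@@H]1OC(C)(C)O[C@H]1C=C | intermediate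
10 | (2S,6R)‑2‑[(4R,5S)‑5‑ethenyl‑2,2‑dimethyl‑1,3‑dioxolan‑4‑yl]‑6‑methyloct‑7‑en‑2‑ol | C=C[C@H](C)CCC[C@](C)(O)[C@@H]1OC(C)(C)O[C@H]1C=C | intermediate
11 | (3S,4R,5S,9R)‑5,9‑dimethylundeca‑1,10‑diene‑3,4,5‑triol | C=C[C@H](C)CCC[C@](C)(O)[C@H](O)[C@@H](O)C=C | intermediate
12 | 2‑(bromomethyl)prop‑2‑enoic acid | C=C(CBr)C(=O)O | starting material
13 | 2‑(bromomethyl)prop‑2‑enoyl chloride | C=C(CBr)C(=O)Cl | intermediate
14 | (3S,4R,5S,9R)‑4,5‑dihydroxy‑5,9‑dimethylundeca‑1,10‑dien‑3‑yl 2‑(bromomethyl)prop‑2‑enoate | C=C[C@H](C)CCC[C@](C)(O)[C@H](O)[C@@H](OC(=O)C(=C)CBr)C=C | intermediate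
15 | (3S,4R,5S,9R)‑3‑{[2‑(bromomethyl)prop‑2‑enoyl]oxy}‑5‑hydroxy‑5,9‑dimethylundeca‑1,10‑dien‑4‑yl 2‑methylpropanoate | C=C[C@H](C)CCC[C@](C)(O)[C@H](OC(=O)C(C)C)[C@@H](OC(=O)C(=C)CBr)C=C | intermediate
16 | (1R,2S,6R)‑1‑[(2S)‑4‑(bromomethyl)‑5‑oxo‑2,5‑dihydrofuran‑2‑yl]‑2‑hydroxy‑2,6‑dimethyloct‑7‑en‑1‑yl 2‑methylpropanoate | C=C[C@H](C)CCC[C@](C)(O)[C@H](OC(=O)C(C)C)[C@H]1OC(=O)C(CBr)=C1 | intermediate
17 | (1R,2S,6R)‑1‑[(2S)‑4‑(bromomethyl)‑5‑oxo‑2,5‑dihydrofuran‑2‑yl]‑2,7,8‑trihydroxy‑2,6‑dimethyloctyl 2‑methylpropanoate (both C‑7 epimers of the octyl chain) | OCC(O)[C@H](C)CCC[C@](C)(O)[C@H](OC(=O)C(C)C)[C@H]1OC(=O)C(CBr)=C1 | intermediate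
18 | (1R,2S,6R)‑1‑[(2S)‑4‑(bromomethyl)‑5‑oxo‑2,5‑dihydrofuran‑2‑yl]‑2‑hydroxy‑2,6‑dimethyl‑7,8‑dioxooctyl 2‑methylpropanoate | O=CC(=O)[C@H](C)CCC[C@](C)(O)[C@H](OC(=O)C(C)C)[C@H]1OC(=O)C(CBr)=C1 | intermediate
19 | (3aR,4R,6R,10S,11R,11aS)‑4,10‑dihydroxy‑6,10‑dimethyl‑3‑methylidene‑2,5‑dioxododecahydrocyclodeca[b]furan‑11‑yl 2‑methylpropanoate; germacrane numbering (4S,5R,6S,7R,8R,10R)‑4,8‑dihydroxy‑5‑(2‑methylpropanoyloxy)‑9‑oxogermacr‑11(13)‑en‑12,6‑olide | C=C1C(=O)O[C@H]2[C@H]1[C@@H](O)C(=O)[C@H](C)CCC[C@](C)(O)[C@@H]2OC(=O)C(C)C | intermediate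
20 | (2R)‑2‑methylbutanoic acid | CC[C@@H](C)C(=O)O | starting material
21 | (3aS,4R,6R,10S,11R,11aS)‑10‑hydroxy‑6,10‑dimethyl‑3‑methylidene‑4‑{[(2R)‑2‑methylbutanoyl]oxy}‑2,5‑dioxododecahydrocyclodeca[b]furan‑11‑yl 2‑methylpropanoate; germacrane numbering (4S,5R,6S,7S,8R,10R) | C=C1C(=O)O[C@H]2[C@H]1[C@@H](OC(=O)[C@H](C)CC)C(=O)[C@H](C)CCC[C@](C)(O)[C@@H]2OC(=O)C(C)C | target

**Totals and risks**
Total step count: 12. Longest linear sequence: 11 steps (1 → 21 through steps 1, 2, 4–12).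

The three steps most likely to fail:

Step 11 (the proposed ring closure). The 2‑oxoaldehyde may be reduced directly to a ketyl, the chain may oligomerise, or the ring may not close under photocatalytic turnover. The fallback sets out from 18 and comes back at 19. It closes the same bond by ground‑state organochromium chemistry with no light and no photocatalyst: stoichiometric CrCl2 in THF/DMF with syringe‑pump addition of 18 in the dark, the allylchromium being made by two one‑electron reductions of the bromide by the metal salt itself. This classical Nozaki–Hiyama–Kishi allylation is known for 3‑(bromomethyl)furan‑2(5H)‑ones adding to aldehydes and for ten‑membered ring closures. It makes no new compound (F0).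

Step 6 (site‑selective acylation of the triol). The two secondary hydroxyls may not be told apart well enough, or the bromide may be lost. The fallback sets out from 11 and comes back at 15, bypassing 14 and step 7. It separates the two oxygens by a protecting‑group detour. TBSCl and imidazole in DMF at 0 °C silylate only the less hindered allylic hydroxyl and give (3S,4R,5S,9R)‑3‑{[tert‑butyl(dimethyl)silyl]oxy}‑5,9‑dimethylundeca‑1,10‑diene‑4,5‑diol F1. Isobutyric anhydride, Et3N and DMAP (no bromide is present yet) then give (3S,4R,5S,9R)‑3‑{[tert‑butyl(dimethyl)silyl]oxy}‑5‑hydroxy‑5,9‑dimethylundeca‑1,10‑dien‑4‑yl 2‑methylpropanoate F2. HF·pyridine (acidic, so no acyl migration) frees (3S,4R,5S,9R)‑3,5‑dihydroxy‑5,9‑dimethylundeca‑1,10‑dien‑4‑yl 2‑methylpropanoate F3, which is acylated at its only secondary hydroxyl with acid chloride 13 and collidine to give 15.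

Step 5 (configuration at C‑4). If methyl adds through an open Felkin–Anh transition state instead of the magnesium chelate, the C‑4 epimer results. The fallback sets out from 6 and comes back at 10, and so at 11 after the same acid hydrolysis. It keeps that facial preference and exchanges the order in which the two carbon groups arrive. Ester 6 is converted through Weinreb amide 8 with MeMgBr into 1‑[(4R,5S)‑5‑ethenyl‑2,2‑dimethyl‑1,3‑dioxolan‑4‑yl]ethan‑1‑one F4. Grignard reagent 7 is then added to this methyl ketone in THF, so the chain now enters where methyl would have gone and the (4S) alcohol 10 is formed.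

**Further compounds**
F0 | step 11 | none | none
F1 | step 6 | (3S,4R,5S,9R)‑3‑{[tert‑butyl(dimethyl)silyl]oxy}‑5,9‑dimethylundeca‑1,10‑diene‑4,5‑diol | C=C[C@H](C)CCC[C@](C)(O)[C@H](O)[C@@H](O[Si](C)(C)C(C)(C)C)C=C
F2 | step 6 | (3S,4R,5S,9R)‑3‑{[tert‑butyl(dimethyl)silyl]oxy}‑5‑hydroxy‑5,9‑dimethylundeca‑1,10‑dien‑4‑yl 2‑methylpropanoate | C=C[C@H](C)CCC[C@](C)(O)[C@H](OC(=O)C(C)C)[C@@H](O[Si](C)(C)C(C)(C)C)C=C
F3 | step 6 | (3S,4R,5S,9R)‑3,5‑dihydroxy‑5,9‑dimethylundeca‑1,10‑dien‑4‑yl 2‑methylpropanoate | C=C[C@H](C)CCC[C@](C)(O)[C@H](OC(=O)C(C)C)[C@@H](O)C=C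
F4 | step 5 | 1‑[(4R,5S)‑5‑ethenyl‑2,2‑dimethyl‑1,3‑dioxolan‑4‑yl]ethan‑1‑one | CC(=O)[C@@H]1OC(C)(C)O[C@H]1C=C
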